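**Retrosynthetic overview**

- Rings A and B, all twenty skeletal carbons, C5, C9, C10 and the 6α-oxygen are taken intact from larixol (1). In the rings the target differs only at C8 of ring B, which carries 8α-OH and 8β-CH3 where 1 has the exocyclic C8=C17 methylene.
- C8–O disconnection: the C8 carbinol is traced to the 8α,17-spiro-oxirane 2, made from 1 by α-face peracid oxygen transfer. This oxirane is the only ring formed; rings A and B are bought.
- C12=C13 disconnection: the 12E,14-diene is traced to the tertiary allylic C13 acetate of epoxy diacetate 3, eliminated with zerovalent palladium to diene 4 while the oxirane masks C8. Hydride at C17 then gives diol 5.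
- O6–acyl disconnection: angelic acid (6), through mixed anhydride 7, esterifies the secondary 6α-hydroxyl of 5 last to give target 8.

Key step: step 1

Assumption: larixol (13S) is taken as a purchasable larch diterpenoid; α and β follow the labdane convention with the C20 methyl on C10 as β.

**Route**

Step 1
Reactants: 1 larixol, (13S)-labda-8(17),14-diene-6α,13-diol
Product: 2 (13S)-8α,17-epoxylabd-14-ene-6α,13-diol (spiro-oxirane on C8, oxygen α, C17 β)
Conditions: mCPBA (1.05 equiv), NaHCO3, CH2Cl2, 0 °C
Reagents that add atoms: mCPBA, O=C(OO)c1cccc(Cl)c1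
Why: This is a Prilezhaev epoxidation, in which the peracid passes its terminal oxygen to the alkene through the concerted butterfly transition state; the closest known case is the peracid epoxidation of the exocyclic methylene of labd-8(17)-enes. The oxirane closes as a three-membered spiro ring on C8 in that single step, both C–O bonds forming on one face, with no carbocation and no carbocycle closure. The new stereocentre C8 is set by the axial C20 methyl on C10, which blocks the axial β trajectory at C8 and leaves the equatorial α face open; the 6α-hydroxyl on that face can hydrogen-bond the peracid and should reinforce the delivery. The step needs chemoselectivity between two alkenes and facial selectivity at one: the first rests on the higher nucleophilicity of the 1,1-disubstituted C8=C17 over the monosubstituted C14=C15 vinyl group with one equivalent of oxidant at 0 °C, the second on the C20 methyl. Solid NaHCO3 takes up the 3-chlorobenzoic acid so that neither the 13-hydroxyl nor the 6-hydroxyl opens the acid-sensitive oxirane.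

Step 2
Reactants: 2 (13S)-8α,17-epoxylabd-14-ene-6α,13-diol
Product: 3 (13S)-6α,13-diacetoxy-8α,17-epoxylabd-14-ene
Conditions: Ac2O, Et3N, DMAP, CH2Cl2, rt to 40 °C
Reagents that add atoms: acetic anhydride, CC(=O)OC(C)=O
Why: DMAP-catalysed acylation (Steglich-type acyl transfer through the N-acetylpyridinium ion) should esterify the secondary 6α-hydroxyl quickly and the tertiary allylic 13-hydroxyl on warming, the basic medium leaving the oxirane closed, and no stereocentre is formed or touched.

Step 3
Reactants: 3 (13S)-6α,13-diacetoxy-8α,17-epoxylabd-14-ene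
Product: 4 6α-acetoxy-8α,17-epoxylabda-12E,14-diene
Conditions: Pd(PPh3)4 (5 mol%), Et3N, 1,4-dioxane, 100 °C
Reagents that add atoms: none
Why: In this Tsuji-type palladium-catalysed elimination zerovalent palladium ionises only the allylic C13 acetate to an η3-allyl complex of divalent palladium over C13–C15, which loses a C12 hydrogen to give the conjugated diene, the 12E geometry being favoured because C11 turns away from the metal-bound allyl unit and the E-trisubstituted diene is the more stable, while the non-allylic 6-acetate and the non-vinylic oxirane cannot ionise; the C13 stereocentre is removed and no new one is made.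

Step 4
Reactants: 4 6α-acetoxy-8α,17-epoxylabda-12E,14-diene
Product: 5 labda-12E,14-diene-6α,8α-diol
Conditions: LiAlH4, THF, 0 °C to reflux; then H2O, aq NaOH
Reagents that add atoms: none
Why: In this hydride reduction LiAlH4 opens the oxirane by SN2 attack at the unhindered primary C17, so the C8–O bond and with it the 8α-oxygen and 8β-methyl configuration from step 1 are kept, and in the same flask it cleaves the 6-acetate, the unactivated conjugated diene being inert to hydride.

Step 5
Reactants: 5 labda-12E,14-diene-6α,8α-diol; 6 angelic acid
Product: 8 6α-angeloyloxylabda-12E,14-dien-8α-ol, via angelic 2,4,6-trichlorobenzoic anhydride 7 (not isolated)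
Conditions: 6, 2,4,6-Cl3C6H2COCl, Et3N, toluene, rt; then 5, 80 °C
Reagents that add atoms: 2,4,6-trichlorobenzoyl chloride, O=C(Cl)c1c(Cl)cc(Cl)cc1Cl (its aroyl group is held in 7 and leaves again on the way to 8)
Why: In this Yamaguchi esterification the secondary 6α-hydroxyl attacks the angeloyl carbonyl of mixed anhydride 7, whose aroyl carbonyl is shielded by two ortho chlorines, the tertiary 8α-hydroxyl staying free, and leaving out DMAP or any other nucleophilic catalyst should keep the Z double bond from isomerising to the tiglate; no stereocentre is touched.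

**Compound list**

1 | larixol, (13S)-labda-8(17),14-diene-6α,13-diol | C=C[C@@](C)(O)CC[C@@H]1[C@@]2(C)CCCC(C)(C)[C@@H]2[C@@H](O)CC1=C | starting material
2 | (13S)-8α,17-epoxylabd-14-ene-6α,13-diol | C=C[C@@](C)(O)CC[C@@H]1[C@@]2(C)CCCC(C)(C)[C@@H]2[C@@H](O)C[C@@]1(C3)O3 | intermediate
3 | (13S)-6α,13-diacetoxy-8α,17-epoxylabd-14-ene | C=C[C@@](C)(OC(C)=O)CC[C@@H]1[C@@]2(C)CCCC(C)(C)[C@@H]2[C@@H](OC(C)=O)C[C@@]1(C3)O3 | intermediate
4 | 6α-acetoxy-8α,17-epoxylabda-12E,14-diene | C=C/C(C)=C/C[C@@H]1[C@@]2(C)CCCC(C)(C)[C@@H]2[C@@H](OC(C)=O)C[C@@]1(C3)O3 | intermediate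
5 | labda-12E,14-diene-6α,8α-diol | C=C/C(C)=C/C[C@@H]1[C@@]2(C)CCCC(C)(C)[C@@H]2[C@@H](O)C[C@@]1(C)O | intermediate
6 | angelic acid, (Z)-2-methylbut-2-enoic acid | C/C=C(/C)C(=O)O | starting material
7 | angelic 2,4,6-trichlorobenzoic anhydride | C/C=C(/C)C(=O)OC(=O)c1c(Cl)cc(Cl)cc1Cl | intermediate
8 | 6α-angeloyloxylabda-12E,14-dien-8α-ol | C=C/C(C)=C/C[C@@H]1[C@@]2(C)CCCC(C)(C)[C@@H]2[C@@H](OC(=O)/C(C)=C\C)C[C@@]1(C)O | target

**Step count**

Total steps: 5. Longest linear sequence: 5 steps, from larixol (1).

**Steps most likely to fail**

Step 3. The η3-allyl complex may lose hydrogen from C16 instead of C12, or lose it through the rotamer that places C11 next to the vinyl terminus, so the new double bond is laid down without regio- or stereocontrol; acetate may also return to C15. The fallback sets out from 3 and replaces stereoselective elimination by stereoselective olefination. The elimination is run only to consumption of 3, and the mixture of 4 and its geometrical isomer 6α-acetoxy-8α,17-epoxylabda-12Z,14-diene F1 is ozonised exhaustively (O3, CH2Cl2/MeOH, −78 °C; Me2S). Both isomers should converge on 6α-acetoxy-8α,17-epoxy-13,14,15,16-tetranorlabdan-12-al F2, and material that lost hydrogen from C16 is degraded to a more polar by-product and removed. Wittig reaction of F2 with the stabilised ylide 2-(triphenylphosphoranylidene)propanal (toluene, 80 °C) should give 6α-acetoxy-8α,17-epoxy-15-norlabd-12E-en-14-al F3, the E geometry following from the usual preference of stabilised ylides. Methylenation with Ph3P=CH2 (Ph3PCH3Br, KOtBu, THF, 0 °C) comes back to the route at 4 as the 12E isomer only.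

Step 5. The angeloyl group may isomerise from Z to E during activation or acyl transfer, or the hindered 6α-hydroxyl may acylate too slowly at a temperature that keeps the Z geometry. The fallback sets out from 5 and builds the Z-enoate on the substrate. Esterification of O6 with 2-[bis(2,2,2-trifluoroethoxy)phosphoryl]propanoic acid (EDC·HCl, DMAP, CH2Cl2) should give 6α-{2-[bis(2,2,2-trifluoroethoxy)phosphoryl]propanoyloxy}labda-12E,14-dien-8α-ol F4 (both epimers at the phosphonate carbon serve). Still–Gennari olefination with acetaldehyde (KN(SiMe3)2, 18-crown-6, THF, −78 °C) should then deliver the Z-2-methylbut-2-enoate and come back to the route at 8.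

Step 1. The free 13-hydroxyl or 6-hydroxyl may open the new oxirane under traces of acid (cyclo-etherification), the hydroxyl-bearing vinyl group may be oxidised as well, or facial selectivity may erode. The fallback sets out from 1, masks both hydroxyls before the oxygen transfer, and uses an acid-free oxidant. Acetylation (Ac2O, Et3N, DMAP, CH2Cl2) should give (13S)-6α,13-diacetoxylabda-8(17),14-diene F5, which has no internal nucleophile or directing hydroxyl. Epoxidation of F5 with dimethyldioxirane in acetone at 0 °C, again from the α face under control of the C20 methyl, comes back to the route at 3.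

**Further compounds**

F1 | step 3 | 6α-acetoxy-8α,17-epoxylabda-12Z,14-diene | C=C/C(C)=C\C[C@@H]1[C@@]2(C)CCCC(C)(C)[C@@H]2[C@@H](OC(C)=O)C[C@@]1(C3)O3
F2 | step 3 | 6α-acetoxy-8α,17-epoxy-13,14,15,16-tetranorlabdan-12-al | O=CC[C@@H]1[C@@]2(C)CCCC(C)(C)[C@@H]2[C@@H](OC(C)=O)C[C@@]1(C3)O3
F3 | step 3 | 6α-acetoxy-8α,17-epoxy-15-norlabd-12E-en-14-al | O=C/C(C)=C/C[C@@H]1[C@@]2(C)CCCC(C)(C)[C@@H]2[C@@H](OC(C)=O)C[C@@]1(C3)O3
F4 | step 5 | 6α-{2-[bis(2,2,2-trifluoroethoxy)phosphoryl]propanoyloxy}labda-12E,14-dien-8α-ol | C=C/C(C)=C/C[C@@H]1[C@@]2(C)CCCC(C)(C)[C@@H]2[C@@H](OC(=O)C(C)P(=O)(OCC(F)(F)F)OCC(F)(F)F)C[C@@]1(C)O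
F5 | step 1 | (13S)-6α,13-diacetoxylabda-8(17),14-diene | C=C[C@@](C)(OC(C)=O)CC[C@@H]1[C@@]2(C)CCCC(C)(C)[C@@H]2[C@@H](OC(C)=O)CC1=C
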